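Retrosynthesis cuts, in order: C23–C24 (ring-closing aldol bond, with C25 carried as a ketone), C7–C8 (ketone synthesis), C17–C18 (diene), then ester O2–C3 and amide N27–C28.
Enabling feature: in the 28-membered ring the C22,C23-diol is followed by C24H2 and the C25 carbinol, whose other neighbour C26H2 carries the lactam nitrogen N27. This is an aldol retron: C23 is an α-silyloxy aldehyde carbon and C24 the enolate carbon of an N-acylaminomethyl ketone, made regiospecifically from a chloromethyl ketone.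
Forward: Suzuki coupling (C17–C18), then Fukuyama ketone synthesis (C7–C8) joins a thioester that already carries the ester and amide; desilylation and double oxidation give the seco keto aldehyde; a chromium Reformatsky-type macro-aldol closes the ring; 1,3-anti reduction and desilylation finish.
Stereochemistry: C4/C6 by double Evans methylation of a C2-symmetric bis-imide; C1 from (S)-2-hydroxypentanoic acid; C15 by copper-catalysed asymmetric allylic ethylation; C22 from (R)-butanetriol acetonide; C18=C19 by anti-carbomagnesiation/iodination; C16=C17 by cross-metathesis; C23 by Felkin–Anh control in the ring closure; C25 by hydroxyl-directed reduction.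
Helpers: the chlorine is lost in the ring closure, the C25 ketone is reduced in step 24, and the C22 silyl ether is removed in step 25.

Key step: step 23

Remarks
- Numbering: positions refer to the 28-membered ring, with C1 the propyl-bearing carbon, O2 the ester oxygen, C3 the ester carbonyl, onward to C26, N27 and C28 (lactam carbonyl); the target is then (1S,4S,6S,15R,16E,18Z,22R,23S,25S).
- Assumption: (R,R)-Taniaphos is taken to give the (R)-configured SN2′ product in step 15; if the sense is opposite, the (S,S)-ligand is used with nothing else changed.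
- Assumption: (S)-2-hydroxypentanoic acid and (S)-1-amino-3-chloropropan-2-ol hydrochloride are bought as single enantiomers (the chlorohydrin centre is later oxidised, so its configuration only serves to keep intermediates single isomers).

Step 1
Reactants: 1 (S)-4-benzyl-1,3-oxazolidin-2-one; 2 pentanedioyl dichloride
Product: 3 1,5-bis[(S)-4-benzyl-2-oxo-1,3-oxazolidin-3-yl]pentane-1,5-dione
Conditions: 1 (2.1 equiv), n-BuLi, THF, –78 °C; then 2, –78 → 0 °C
Reagents that add atoms: none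
Why: N-acylation of the lithiated oxazolidinone by both acyl chloride groups should give the C2-symmetric bis-imide; no stereocentre is formed.

Step 2
Reactants: 3 1,5-bis[(S)-4-benzyl-2-oxo-1,3-oxazolidin-3-yl]pentane-1,5-dione
Product: 4 (2S,4S)-1,5-bis[(S)-4-benzyl-2-oxo-1,3-oxazolidin-3-yl]-2,4-dimethylpentane-1,5-dione
Conditions: NaN(SiMe3)2 (2.3 equiv), THF, –78 °C; MeI (10 equiv), –78 → –40 °C
Reagents that add atoms: iodomethane, CI
Why: Double Evans asymmetric alkylation: each chelated Z-sodium enolate should be methylated on the face opposite the benzyl group of its own (S)-auxiliary, so both new centres (future C4 and C6) are S, and the minor isomer is a separable diastereomer.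

Step 3
Reactants: 4 (2S,4S)-1,5-bis[(S)-4-benzyl-2-oxo-1,3-oxazolidin-3-yl]-2,4-dimethylpentane-1,5-dione
Product: 5 (2S,4S)-2,4-dimethylpentanedioic acid
Conditions: LiOH, 30% H2O2, THF/H2O (3:1), 0 °C; Na2SO3; then 1 M HCl
Reagents that add atoms: hydrogen peroxide, OO
Why: Evans auxiliary cleavage: lithium hydroperoxide attacks the exocyclic imide carbonyls selectively and should release the diacid without epimerisation.

Step 4
Reactants: 5 (2S,4S)-2,4-dimethylpentanedioic acid
Product: 7 (2S,4S)-5-(ethylsulfanyl)-2,4-dimethyl-5-oxopentanoic acid, via trans-dimethylglutaric anhydride 6 (not isolated)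
Conditions: DCC, CH2Cl2, 0 °C → rt, filter; then EtSH, Et3N (cat.), DMAP (cat.), CH2Cl2, 0 °C → rt
Reagents that add atoms: ethanethiol, CCS
Why: Carbodiimide dehydration should close the six-membered anhydride under neutral conditions, and because the trans-anhydride is C2-symmetric, thiolysis at either carbonyl gives the same mono-thioester acid.

Step 5
Reactants: 8 (S)-1-amino-3-chloropropan-2-ol hydrochloride
Product: 9 (S)-3-chloro-2-(triethylsilyloxy)propan-1-amine
Conditions: TESCl (1.1 equiv), imidazole (3 equiv), CH2Cl2, 0 °C; aq. NaHCO3 work-up; used at once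
Reagents that add atoms: chlorotriethylsilane, CC[Si](Cl)(CC)CC
Why: Silyl ether formation with silyl chloride/imidazole; any N-silylamine is hydrolysed on aqueous work-up, so the O-silyl ether of the amino alcohol should result.

Step 6
Reactants: 9 (S)-3-chloro-2-(triethylsilyloxy)propan-1-amine; 10 (S)-2-hydroxypentanoic acid
Product: 11 (S)-N-[(S)-3-chloro-2-(triethylsilyloxy)propyl]-2-hydroxypentanamide
Conditions: EDC·HCl, HOBt, CH2Cl2, 0 °C → rt
Reagents that add atoms: none
Why: Carbodiimide/HOBt amide coupling; the primary amine is far more nucleophilic than the α-hydroxyl, and the (S)-centre (future C1) is not touched.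

Step 7
Reactants: 7 (2S,4S)-5-(ethylsulfanyl)-2,4-dimethyl-5-oxopentanoic acid; 11 (S)-N-[(S)-3-chloro-2-(triethylsilyloxy)propyl]-2-hydroxypentanamide
Product: 12 (S)-1-{[(S)-3-chloro-2-(triethylsilyloxy)propyl]amino}-1-oxopentan-2-yl (2S,4S)-5-(ethylsulfanyl)-2,4-dimethyl-5-oxopentanoate
Conditions: EDC·HCl, DMAP, CH2Cl2, 0 °C → rt
Reagents that add atoms: none
Why: Steglich esterification of the free carboxyl group with the secondary α-hydroxy amide (O2–C3 bond); the thioester, silyl ether and alkyl chloride are inert.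

Step 8
Reactants: 13 (R)-2-(2,2-dimethyl-1,3-dioxolan-4-yl)ethan-1-ol
Product: 14 (R)-4-(2-bromoethyl)-2,2-dimethyl-1,3-dioxolane
Conditions: CBr4, PPh3, pyridine (cat.), CH2Cl2, 0 °C
Reagents that add atoms: carbon tetrabromide, BrC(Br)(Br)Br
Why: Appel bromination of the primary alcohol; the trace of base protects the acetonide, and the stereocentre (future C22) is remote.

Step 9
Reactants: 14 (R)-4-(2-bromoethyl)-2,2-dimethyl-1,3-dioxolane; 15 prop-2-yn-1-ol
Product: 18 (Z)-2-{2-[(R)-2,2-dimethyl-1,3-dioxolan-4-yl]ethyl}-3-iodoprop-2-en-1-ol, via alkylmagnesium bromide 16 (not isolated), via alkenylmagnesium alkoxide 17 (not isolated)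
Conditions: 14 (2.5 equiv), Mg, THF; then 15 (1 equiv), CuI (15 mol %), THF, rt → 45 °C; then I2, –40 → 0 °C; H2O work-up
Reagents that add atoms: iodine, II
Why: Grignard formation, then CuI-catalysed anti-carbomagnesiation of the magnesium alkoxide of propargyl alcohol: the alkoxide directs trans addition to a chelated alkenylmagnesium with Mg cis to CH2O, and iodinolysis with retention fixes the C18=C19 geometry (iodine cis to CH2OH, chain trans).

Step 10
Reactants: 18 (Z)-2-{2-[(R)-2,2-dimethyl-1,3-dioxolan-4-yl]ethyl}-3-iodoprop-2-en-1-ol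
Product: 19 (R)-4-[(Z)-4-iodo-3-(methoxymethyl)but-3-en-1-yl]-2,2-dimethyl-1,3-dioxolane
Conditions: NaH, MeI, THF, 0 °C → rt
Reagents that add atoms: iodomethane, CI
Why: Williamson ether synthesis on the allylic alkoxide; the alkenyl iodide and the acetonide are stable to NaH.

Step 11
Reactants: 19 (R)-4-[(Z)-4-iodo-3-(methoxymethyl)but-3-en-1-yl]-2,2-dimethyl-1,3-dioxolane
Product: 20 (2R,5Z)-6-iodo-5-(methoxymethyl)hex-5-ene-1,2-diol
Conditions: AcOH/H2O (4:1), 40 °C
Reagents that add atoms: none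
Why: Acid-catalysed acetonide hydrolysis; the alkenyl iodide and the allylic methyl ether are stable to aqueous acetic acid.

Step 12
Reactants: 20 (2R,5Z)-6-iodo-5-(methoxymethyl)hex-5-ene-1,2-diol
Product: 21 (2R,5Z)-6-iodo-5-(methoxymethyl)-1-(triethylsilyloxy)hex-5-en-2-ol
Conditions: TESCl (1.05 equiv), imidazole, CH2Cl2, –40 °C
Reagents that add atoms: chlorotriethylsilane, CC[Si](Cl)(CC)CC
Why: Kinetically selective silyl ether formation at the primary hydroxyl at low temperature.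

Step 13
Reactants: 21 (2R,5Z)-6-iodo-5-(methoxymethyl)-1-(triethylsilyloxy)hex-5-en-2-ol
Product: 22 tert-butyl{[(2R,5Z)-6-iodo-5-(methoxymethyl)-1-(triethylsilyloxy)hex-5-en-2-yl]oxy}dimethylsilane
Conditions: TBSOTf, 2,6-lutidine, CH2Cl2, –78 °C
Reagents that add atoms: tert-butyldimethylsilyl trifluoromethanesulfonate, CC(C)(C)[Si](C)(C)OS(=O)(=O)C(F)(F)F
Why: Silylation of the secondary hydroxyl with the silyl triflate gives the bulky, non-chelating C22 ether needed later; the primary TES ether survives at –78 °C.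

Step 14
Reactants: 23 5-bromopent-1-ene; 24 (E)-1,4-dibromobut-2-ene
Product: 25 (E)-1,6-dibromohex-2-ene
Conditions: 24 (3 equiv), second-generation Grubbs catalyst RuCl2(=CHPh)(H2IMes)(PCy3) (2 mol %), CH2Cl2, 40 °C; distillation
Reagents that add atoms: none
Why: Olefin cross-metathesis between the terminal alkene and the symmetrical allylic dibromide should give the thermodynamically favoured E-allylic bromide.

Step 15
Reactants: 25 (E)-1,6-dibromohex-2-ene; 26 ethylmagnesium bromide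
Product: 27 (R)-6-bromo-3-ethylhex-1-ene
Conditions: CuBr·SMe2 (1 mol %), (R,R)-Taniaphos (1.2 mol %), 26 (1.2 equiv), CH2Cl2, –75 °C
Reagents that add atoms: none
Why: Copper-catalysed asymmetric allylic alkylation (SN2′): the chiral ferrocenyl diphosphine–copper complex should deliver ethyl to the γ-carbon with branched selectivity and set the future C15 centre as R, while the unactivated primary bromide does not react at –75 °C.

Step 16
Reactants: 27 (R)-6-bromo-3-ethylhex-1-ene; 28 4-chloro-N-methoxy-N-methylbutanamide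
Product: 30 (R)-1-chloro-8-ethyldec-9-en-4-one, via hexenylmagnesium bromide 29 (not isolated)
Conditions: Mg, THF, rt; then 28, THF, 0 °C; H2O work-up
Reagents that add atoms: none
Why: Weinreb ketone synthesis: the Grignard reagent adds once to the N-methoxy-N-methylamide (stable chelated tetrahedral intermediate) to give the C11 ketone, leaving the alkyl chloride and the stereocentre untouched.

Step 17
Reactants: 30 (R)-1-chloro-8-ethyldec-9-en-4-one; 31 2-ethenyl-4,4,5,5-tetramethyl-1,3,2-dioxaborolane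
Product: 32 (R,E)-1-chloro-8-ethyl-10-(4,4,5,5-tetramethyl-1,3,2-dioxaborolan-2-yl)dec-9-en-4-one
Conditions: 31 (3 equiv), second-generation Grubbs catalyst RuCl2(=CHPh)(H2IMes)(PCy3) (5 mol %), CH2Cl2, 40 °C
Reagents that add atoms: none
Why: Olefin cross-metathesis with the vinyl boronate should give the E-alkenyl boronate under thermodynamic control (future C16=C17); the ketone and chloride are tolerated.

Step 18
Reactants: 32 (R,E)-1-chloro-8-ethyl-10-(4,4,5,5-tetramethyl-1,3,2-dioxaborolan-2-yl)dec-9-en-4-one; 22 tert-butyl{[(2R,5Z)-6-iodo-5-(methoxymethyl)-1-(triethylsilyloxy)hex-5-en-2-yl]oxy}dimethylsilane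
Product: 33 (8R,9E,11Z,15R)-15-(tert-butyldimethylsilyloxy)-1-chloro-8-ethyl-12-(methoxymethyl)-16-(triethylsilyloxy)hexadeca-9,11-dien-4-one
Conditions: Pd(dppf)Cl2 (5 mol %), K3PO4 (3 equiv), THF/H2O (10:1), rt
Reagents that add atoms: none
Why: Suzuki–Miyaura coupling with retention of both alkene geometries builds the (16E,18Z)-diene (C17–C18 bond); the mild phosphate base at room temperature should leave the γ-chloro ketone and the silyl ethers intact.

Step 19
Reactants: 33 (8R,9E,11Z,15R)-15-(tert-butyldimethylsilyloxy)-1-chloro-8-ethyl-12-(methoxymethyl)-16-(triethylsilyloxy)hexadeca-9,11-dien-4-one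
Product: 34 (8R,9E,11Z,15R)-15-(tert-butyldimethylsilyloxy)-8-ethyl-1-iodo-12-(methoxymethyl)-16-(triethylsilyloxy)hexadeca-9,11-dien-4-one
Conditions: NaI, NaHCO3 (cat.), acetone, 56 °C, dark
Reagents that add atoms: sodium iodide, [Na+].[I-]
Why: Finkelstein halide exchange at the primary chloride, driven by precipitation of the chloride salt.

Step 20
Reactants: 34 (8R,9E,11Z,15R)-15-(tert-butyldimethylsilyloxy)-8-ethyl-1-iodo-12-(methoxymethyl)-16-(triethylsilyloxy)hexadeca-9,11-dien-4-one; 12 (S)-1-{[(S)-3-chloro-2-(triethylsilyloxy)propyl]amino}-1-oxopentan-2-yl (2S,4S)-5-(ethylsulfanyl)-2,4-dimethyl-5-oxopentanoate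
Product: 36 (S)-1-{[(S)-3-chloro-2-(triethylsilyloxy)propyl]amino}-1-oxopentan-2-yl (2S,4S,13R,14E,16Z,20R)-20-(tert-butyldimethylsilyloxy)-13-ethyl-17-(methoxymethyl)-2,4-dimethyl-5,9-dioxo-21-(triethylsilyloxy)henicosa-14,16-dienoate, via alkylzinc iodide 35 (not isolated)
Conditions: Zn dust (activated with BrCH2CH2Br, Me3SiCl), LiCl, THF, 30 °C; then 12 (1.2 equiv), PdCl2(PPh3)2 (10 mol %), toluene/THF, rt; H2O work-up
Reagents that add atoms: none
Why: Direct zinc insertion into the primary iodide followed by Fukuyama coupling: zerovalent palladium inserts into the C–S bond of the thioester and the alkylzinc transfers its alkyl group, giving the C7 ketone without epimerising C6 and without touching the ester, amide, C11 ketone or alkyl chloride.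

Step 21
Reactants: 36 (S)-1-{[(S)-3-chloro-2-(triethylsilyloxy)propyl]amino}-1-oxopentan-2-yl (2S,4S,13R,14E,16Z,20R)-20-(tert-butyldimethylsilyloxy)-13-ethyl-17-(methoxymethyl)-2,4-dimethyl-5,9-dioxo-21-(triethylsilyloxy)henicosa-14,16-dienoate
Product: 37 (S)-1-{[(S)-3-chloro-2-hydroxypropyl]amino}-1-oxopentan-2-yl (2S,4S,13R,14E,16Z,20R)-20-(tert-butyldimethylsilyloxy)-13-ethyl-21-hydroxy-17-(methoxymethyl)-2,4-dimethyl-5,9-dioxohenicosa-14,16-dienoate
Conditions: AcOH/THF/H2O (3:1:1), rt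
Reagents that add atoms: none
Why: Acid-catalysed desilylation: the primary and the chlorohydrin triethylsilyl ethers are cleaved far faster than the secondary tert-butyldimethylsilyl ether at C22.

Step 22
Reactants: 37 (S)-1-{[(S)-3-chloro-2-hydroxypropyl]amino}-1-oxopentan-2-yl (2S,4S,13R,14E,16Z,20R)-20-(tert-butyldimethylsilyloxy)-13-ethyl-21-hydroxy-17-(methoxymethyl)-2,4-dimethyl-5,9-dioxohenicosa-14,16-dienoate
Product: 38 (S)-1-[(3-chloro-2-oxopropyl)amino]-1-oxopentan-2-yl (2S,4S,13R,14E,16Z,20R)-20-(tert-butyldimethylsilyloxy)-13-ethyl-17-(methoxymethyl)-2,4-dimethyl-5,9,21-trioxohenicosa-14,16-dienoate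
Conditions: Dess–Martin periodinane (3 equiv), NaHCO3, CH2Cl2, 0 °C → rt; used at once
Reagents that add atoms: none
Why: Dess–Martin oxidation converts the primary C23 alcohol into the aldehyde and the chlorohydrin into the chloromethyl ketone in one buffered, non-epimerising operation.

Step 23
Reactants: 38 (S)-1-[(3-chloro-2-oxopropyl)amino]-1-oxopentan-2-yl (2S,4S,13R,14E,16Z,20R)-20-(tert-butyldimethylsilyloxy)-13-ethyl-17-(methoxymethyl)-2,4-dimethyl-5,9,21-trioxohenicosa-14,16-dienoate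
Product: 41 (1S,4S,6S,15R,16E,18Z,22R,23S)-22-(tert-butyldimethylsilyloxy)-23-hydroxy-25-oxo macrocycle (28-membered lactone–lactam), via iodomethyl ketone 39 (not isolated), via trivalent chromium enolate 40 (not isolated)
Conditions: 38 added by syringe pump over 12 h to CrCl2 (10 equiv), LiI (2 equiv), THF, rt (final 0.001 M); aq. sodium potassium tartrate work-up
Reagents that add atoms: none
Why: In situ Finkelstein exchange gives iodomethyl ketone 39, which two one-electron transfers from CrCl2 convert regiospecifically into the trivalent chromium enolate 40 (C24=C25–O–Cr); this non-basic enolate adds to the C23 aldehyde through a closed six-membered transition state. The closest known reaction types are the chromium Reformatsky reaction of α-halo ketones with aldehydes and chromium-mediated (Nozaki–Hiyama–Kishi) macrocyclisations onto aldehydes. The 28-membered ring closes in a 28-exo-trig mode at the aldehyde (enolendo at the enolate), helped by the conformational restriction of the ester, lactam, diene and ketone sp2 units and by high dilution. The new C23 stereocentre is controlled by the adjacent C22 silyloxy group: attack anti to the C–OTBS bond (polar Felkin–Anh/Cornforth, no chelation by the bulky silyl ether) should give the 22,23-anti, that is (23S), carbinol. The step needs aldehyde-over-ketone chemoselectivity (chromium enolates should not add to the C7 and C11 ketones), a single enolate regioisomer (fixed by the halogen position, not by deprotonation, so C6, C22 and C26 stay untouched), and ring closure over oligomerisation (slow addition).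

Step 24
Reactants: 41 (1S,4S,6S,15R,16E,18Z,22R,23S)-22-(tert-butyldimethylsilyloxy)-23-hydroxy-25-oxo macrocycle
Product: 42 (1S,4S,6S,15R,16E,18Z,22R,23S,25S)-22-O-(tert-butyldimethylsilyl) ether of the target
Conditions: Me4NBH(OAc)3 (8 equiv), MeCN/AcOH (1:1), –30 °C
Reagents that add atoms: none
Why: Evans–Saksena reduction: the C23 hydroxyl exchanges onto boron and delivers hydride intramolecularly through a chair transition state, giving the 1,3-anti diol (25S); the C7 and C11 ketones lack a directing hydroxyl and should not be reduced.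

Step 25
Reactants: 42 (1S,4S,6S,15R,16E,18Z,22R,23S,25S)-22-O-(tert-butyldimethylsilyl) ether of the target
Product: 43 target CNP0537735.1
Conditions: HF·pyridine, pyridine, THF, 0 °C → rt
Reagents that add atoms: none
Why: Fluoride-mediated silyl ether cleavage under buffered conditions that should spare the lactone, the 1,5-diketone, the diene and the allylic methyl ether.

Compound list
1 | (S)-4-benzyl-1,3-oxazolidin-2-one | O=C1N[C@@H](Cc2ccccc2)CO1 | starting material
2 | pentanedioyl dichloride | ClC(=O)CCCC(Cl)=O | starting material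
3 | 1,5-bis[(S)-4-benzyl-2-oxo-1,3-oxazolidin-3-yl]pentane-1,5-dione | O=C(CCCC(=O)N1[C@@H](Cc2ccccc2)COC1=O)N1[C@@H](Cc2ccccc2)COC1=O | intermediate
4 | (2S,4S)-1,5-bis[(S)-4-benzyl-2-oxo-1,3-oxazolidin-3-yl]-2,4-dimethylpentane-1,5-dione | O=C([C@@H](C)C[C@H](C)C(=O)N1[C@@H](Cc2ccccc2)COC1=O)N1[C@@H](Cc2ccccc2)COC1=O | intermediate
5 | (2S,4S)-2,4-dimethylpentanedioic acid | OC(=O)[C@@H](C)C[C@H](C)C(=O)O | intermediate
6 | (3S,5S)-3,5-dimethyloxane-2,6-dione | O=C1OC(=O)[C@@H](C)C[C@@H]1C | intermediate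
7 | (2S,4S)-5-(ethylsulfanyl)-2,4-dimethyl-5-oxopentanoic acid | OC(=O)[C@@H](C)C[C@H](C)C(=O)SCC | intermediate
8 | (S)-1-amino-3-chloropropan-2-ol hydrochloride | Cl.NC[C@H](O)CCl | starting material
9 | (S)-3-chloro-2-(triethylsilyloxy)propan-1-amine | NC[C@H](O[Si](CC)(CC)CC)CCl | intermediate
10 | (S)-2-hydroxypentanoic acid | CCC[C@H](O)C(=O)O | starting material
11 | (S)-N-[(S)-3-chloro-2-(triethylsilyloxy)propyl]-2-hydroxypentanamide | CCC[C@H](O)C(=O)NC[C@H](O[Si](CC)(CC)CC)CCl | intermediate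
12 | (S)-1-{[(S)-3-chloro-2-(triethylsilyloxy)propyl]amino}-1-oxopentan-2-yl (2S,4S)-5-(ethylsulfanyl)-2,4-dimethyl-5-oxopentanoate | ClC[C@@H](O[Si](CC)(CC)CC)CNC(=O)[C@H](CCC)OC(=O)[C@@H](C)C[C@H](C)C(=O)SCC | intermediate
13 | (R)-2-(2,2-dimethyl-1,3-dioxolan-4-yl)ethan-1-ol | OCC[C@@H]1COC(C)(C)O1 | starting material
14 | (R)-4-(2-bromoethyl)-2,2-dimethyl-1,3-dioxolane | BrCC[C@@H]1COC(C)(C)O1 | intermediate
15 | prop-2-yn-1-ol | C#CCO | starting material
16 | {2-[(R)-2,2-dimethyl-1,3-dioxolan-4-yl]ethyl}magnesium bromide | Br[Mg]CC[C@@H]1COC(C)(C)O1 | intermediate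
17 | bromomagnesium (Z)-3-(bromomagnesio)-2-{2-[(R)-2,2-dimethyl-1,3-dioxolan-4-yl]ethyl}prop-2-en-1-olate | Br[Mg]/C=C(\CO[Mg]Br)CC[C@@H]1COC(C)(C)O1 | intermediate
18 | (Z)-2-{2-[(R)-2,2-dimethyl-1,3-dioxolan-4-yl]ethyl}-3-iodoprop-2-en-1-ol | I/C=C(\CO)CC[C@@H]1COC(C)(C)O1 | intermediate
19 | (R)-4-[(Z)-4-iodo-3-(methoxymethyl)but-3-en-1-yl]-2,2-dimethyl-1,3-dioxolane | I/C=C(\COC)CC[C@@H]1COC(C)(C)O1 | intermediate
20 | (2R,5Z)-6-iodo-5-(methoxymethyl)hex-5-ene-1,2-diol | I/C=C(\COC)CC[C@@H](O)CO | intermediate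
21 | (2R,5Z)-6-iodo-5-(methoxymethyl)-1-(triethylsilyloxy)hex-5-en-2-ol | I/C=C(\COC)CC[C@@H](O)CO[Si](CC)(CC)CC | intermediate
22 | tert-butyl{[(2R,5Z)-6-iodo-5-(methoxymethyl)-1-(triethylsilyloxy)hex-5-en-2-yl]oxy}dimethylsilane | I/C=C(\COC)CC[C@@H](O[Si](C)(C)C(C)(C)C)CO[Si](CC)(CC)CC | intermediate
23 | 5-bromopent-1-ene | C=CCCCBr | starting material
24 | (E)-1,4-dibromobut-2-ene | BrC/C=C/CBr | starting material
25 | (E)-1,6-dibromohex-2-ene | BrC/C=C/CCCBr | intermediate
26 | ethylmagnesium bromide | CC[Mg]Br | starting material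
27 | (R)-6-bromo-3-ethylhex-1-ene | BrCCC[C@@H](CC)C=C | intermediate
28 | 4-chloro-N-methoxy-N-methylbutanamide | CON(C)C(=O)CCCCl | starting material
29 | [(R)-4-ethylhex-5-en-1-yl]magnesium bromide | Br[Mg]CCC[C@@H](CC)C=C | intermediate
30 | (R)-1-chloro-8-ethyldec-9-en-4-one | ClCCCC(=O)CCC[C@@H](CC)C=C | intermediate
31 | 2-ethenyl-4,4,5,5-tetramethyl-1,3,2-dioxaborolane | C=CB1OC(C)(C)C(C)(C)O1 | starting material
32 | (R,E)-1-chloro-8-ethyl-10-(4,4,5,5-tetramethyl-1,3,2-dioxaborolan-2-yl)dec-9-en-4-one | ClCCCC(=O)CCC[C@@H](CC)/C=C/B1OC(C)(C)C(C)(C)O1 | intermediate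
33 | (8R,9E,11Z,15R)-15-(tert-butyldimethylsilyloxy)-1-chloro-8-ethyl-12-(methoxymethyl)-16-(triethylsilyloxy)hexadeca-9,11-dien-4-one | ClCCCC(=O)CCC[C@@H](CC)/C=C/C=C(\COC)CC[C@@H](O[Si](C)(C)C(C)(C)C)CO[Si](CC)(CC)CC | intermediate
34 | (8R,9E,11Z,15R)-15-(tert-butyldimethylsilyloxy)-8-ethyl-1-iodo-12-(methoxymethyl)-16-(triethylsilyloxy)hexadeca-9,11-dien-4-one | ICCCC(=O)CCC[C@@H](CC)/C=C/C=C(\COC)CC[C@@H](O[Si](C)(C)C(C)(C)C)CO[Si](CC)(CC)CC | intermediate
35 | [(8R,9E,11Z,15R)-15-(tert-butyldimethylsilyloxy)-8-ethyl-12-(methoxymethyl)-4-oxo-16-(triethylsilyloxy)hexadeca-9,11-dien-1-yl]zinc iodide | I[Zn]CCCC(=O)CCC[C@@H](CC)/C=C/C=C(\COC)CC[C@@H](O[Si](C)(C)C(C)(C)C)CO[Si](CC)(CC)CC | intermediate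
36 | (S)-1-{[(S)-3-chloro-2-(triethylsilyloxy)propyl]amino}-1-oxopentan-2-yl (2S,4S,13R,14E,16Z,20R)-20-(tert-butyldimethylsilyloxy)-13-ethyl-17-(methoxymethyl)-2,4-dimethyl-5,9-dioxo-21-(triethylsilyloxy)henicosa-14,16-dienoate | ClC[C@@H](O[Si](CC)(CC)CC)CNC(=O)[C@H](CCC)OC(=O)[C@@H](C)C[C@H](C)C(=O)CCCC(=O)CCC[C@@H](CC)/C=C/C=C(\COC)CC[C@@H](O[Si](C)(C)C(C)(C)C)CO[Si](CC)(CC)CC | intermediate
37 | (S)-1-{[(S)-3-chloro-2-hydroxypropyl]amino}-1-oxopentan-2-yl (2S,4S,13R,14E,16Z,20R)-20-(tert-butyldimethylsilyloxy)-13-ethyl-21-hydroxy-17-(methoxymethyl)-2,4-dimethyl-5,9-dioxohenicosa-14,16-dienoate | ClC[C@@H](O)CNC(=O)[C@H](CCC)OC(=O)[C@@H](C)C[C@H](C)C(=O)CCCC(=O)CCC[C@@H](CC)/C=C/C=C(\COC)CC[C@@H](O[Si](C)(C)C(C)(C)C)CO | intermediate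
38 | (S)-1-[(3-chloro-2-oxopropyl)amino]-1-oxopentan-2-yl (2S,4S,13R,14E,16Z,20R)-20-(tert-butyldimethylsilyloxy)-13-ethyl-17-(methoxymethyl)-2,4-dimethyl-5,9,21-trioxohenicosa-14,16-dienoate | ClCC(=O)CNC(=O)[C@H](CCC)OC(=O)[C@@H](C)C[C@H](C)C(=O)CCCC(=O)CCC[C@@H](CC)/C=C/C=C(\COC)CC[C@@H](O[Si](C)(C)C(C)(C)C)C=O | intermediate
39 | (S)-1-[(3-iodo-2-oxopropyl)amino]-1-oxopentan-2-yl ester analogue of 38 (iodomethyl ketone) | ICC(=O)CNC(=O)[C@H](CCC)OC(=O)[C@@H](C)C[C@H](C)C(=O)CCCC(=O)CCC[C@@H](CC)/C=C/C=C(\COC)CC[C@@H](O[Si](C)(C)C(C)(C)C)C=O | intermediate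
40 | dichlorochromium enolate of 38 (C24=C25–O–CrCl2) | C=C(O[Cr](Cl)Cl)CNC(=O)[C@H](CCC)OC(=O)[C@@H](C)C[C@H](C)C(=O)CCCC(=O)CCC[C@@H](CC)/C=C/C=C(\COC)CC[C@@H](O[Si](C)(C)C(C)(C)C)C=O | intermediate
41 | (1S,4S,6S,15R,16E,18Z,22R,23S)-22-(tert-butyldimethylsilyloxy)-15-ethyl-23-hydroxy-19-(methoxymethyl)-4,6-dimethyl-1-propyl-7,11,25-trioxo 28-membered lactone–lactam (ring numbering as in the remarks) | CCC[C@@H]1OC(=O)[C@@H](C)C[C@H](C)C(=O)CCCC(=O)CCC[C@@H](CC)/C=C/C=C(\COC)CC[C@@H](O[Si](C)(C)C(C)(C)C)[C@@H](O)CC(=O)CNC1=O | intermediate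
42 | (1S,4S,6S,15R,16E,18Z,22R,23S,25S)-22-O-(tert-butyldimethylsilyl) ether of the target | CCC[C@@H]1OC(=O)[C@@H](C)C[C@H](C)C(=O)CCCC(=O)CCC[C@@H](CC)/C=C/C=C(\COC)CC[C@@H](O[Si](C)(C)C(C)(C)C)[C@@H](O)C[C@H](O)CNC1=O | intermediate
43 | CNP0537735.1, (1S,4S,6S,15R,16E,18Z,22R,23S,25S)-15-ethyl-22,23,25-trihydroxy-19-(methoxymethyl)-4,6-dimethyl-1-propyl-7,11-dioxo 28-membered lactone–lactam | CCC[C@@H]1OC(=O)[C@@H](C)C[C@H](C)C(=O)CCCC(=O)CCC[C@@H](CC)/C=C/C=C(\COC)CC[C@@H](O)[C@@H](O)C[C@H](O)CNC1=O | target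

Total step count: 25
Longest linear sequence: 14 steps (13 → 43 through steps 8–13 and 18–25)

Steps most likely to fail

Step 23. Under the high dilution needed, ring closure may be outrun by intermolecular aldol addition (oligomers) or by protonation of the chromium enolate, and facial control at C23 inside the forming ring may be incomplete. The fallback moves the ring closure to another bond: the C23–C24 aldol bond is made intermolecularly and the ring is closed at C17–C18 by an intramolecular Suzuki–Miyaura coupling. It sets out from 22, 32 and 12 and comes back to the route at 41. From 22, AcOH/THF/H2O should give the primary alcohol (2R,5Z)-2-(tert-butyldimethylsilyloxy)-6-iodo-5-(methoxymethyl)hex-5-en-1-ol F1, and Dess–Martin oxidation the aldehyde (2R,5Z)-2-(tert-butyldimethylsilyloxy)-6-iodo-5-(methoxymethyl)hex-5-enal F2. From 32, NaI in acetone should give the iodo boronate (R,E)-8-ethyl-1-iodo-10-(4,4,5,5-tetramethyl-1,3,2-dioxaborolan-2-yl)dec-9-en-4-one F3, and zinc insertion (Zn, LiCl, THF) the reagent [(R,E)-8-ethyl-4-oxo-10-(4,4,5,5-tetramethyl-1,3,2-dioxaborolan-2-yl)dec-9-en-1-yl]zinc iodide F4. Fukuyama coupling of F4 with 12 (PdCl2(PPh3)2, no base, so the alkenyl boronate is not engaged) should give the diketone boronate (S)-1-{[(S)-3-chloro-2-(triethylsilyloxy)propyl]amino}-1-oxopentan-2-yl (2S,4S,13R,14E)-13-ethyl-2,4-dimethyl-5,9-dioxo-15-(4,4,5,5-tetramethyl-1,3,2-dioxaborolan-2-yl)pentadec-14-enoate F5. AcOH/THF/H2O then frees the chlorohydrin, the corresponding (S)-3-chloro-2-hydroxypropyl amide F6, and Dess–Martin periodinane gives the chloromethyl ketone, the corresponding 3-chloro-2-oxopropyl amide F7. Intermolecular chromium Reformatsky reaction of F7 with F2 (CrCl2, LiI, THF, 0.2 M; alkenyl iodides are inert to CrCl2 without a nickel co-catalyst) should give, with the same Felkin–Anh preference, the open-chain aldol (S)-1-{[(4S,5R,8Z)-5-(tert-butyldimethylsilyloxy)-4-hydroxy-9-iodo-8-(methoxymethyl)-2-oxonon-8-en-1-yl]amino}-1-oxopentan-2-yl (2S,4S,13R,14E)-13-ethyl-2,4-dimethyl-5,9-dioxo-15-(4,4,5,5-tetramethyl-1,3,2-dioxaborolan-2-yl)pentadec-14-enoate F8. Ring closure of F8 under high dilution (Pd(PPh3)4, K3PO4, THF/H2O, 0.001 M) should give 41, after which steps 24 and 25 follow unchanged.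

Step 20. Zinc insertion next to the ketone may be slow and the γ-oxoalkylzinc reagent may be protonated before it transfers its alkyl group to the hindered α-branched thioester, leaving reduced chain and unreacted thioester. The fallback avoids any preformed organometallic by a nickel-catalysed reductive cross-electrophile coupling of the iodide with an S-pyridyl thioester. It sets out from 5, 11 and 34 and comes back at 36. Diacid 5 is dehydrated to 6 as in step 4, and 6 is opened by alcohol 11 (DMAP, CH2Cl2; both carbonyls are equivalent) to give (2S,4S)-5-{[(S)-1-{[(S)-3-chloro-2-(triethylsilyloxy)propyl]amino}-1-oxopentan-2-yl]oxy}-2,4-dimethyl-5-oxopentanoic acid F9. 2,2'-Dipyridyl disulfide and PPh3 should convert it into (S)-1-{[(S)-3-chloro-2-(triethylsilyloxy)propyl]amino}-1-oxopentan-2-yl (2S,4S)-2,4-dimethyl-5-oxo-5-(pyridin-2-ylsulfanyl)pentanoate F10. Iodide 34 and F10 are then coupled with NiCl2(dme), 4,4'-di-tert-butyl-2,2'-bipyridine and Mn powder in DMA at rt to give 36.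

Step 9. Carbomagnesiation by the functionalised Grignard reagent may stay incomplete (the reagent is also consumed by the hydroxyl proton and by homocoupling), and the alkenylmagnesium geometry may erode before iodinolysis. The fallback replaces carbomagnesiation by syn-silylformylation of an alkyne. It sets out from 14 and comes back at 19. Alkylation of lithium acetylide–ethylenediamine complex with 14 (DMSO, rt) should give (R)-4-(but-3-yn-1-yl)-2,2-dimethyl-1,3-dioxolane F11. Rhodium-catalysed silylformylation (Me2PhSiH, CO, Rh4(CO)12, Et3N, benzene) places the formyl group on the internal and the silyl group on the terminal carbon, cis to each other, giving (Z)-2-{2-[(R)-2,2-dimethyl-1,3-dioxolan-4-yl]ethyl}-3-[dimethyl(phenyl)silyl]prop-2-enal F12. Luche reduction (NaBH4, CeCl3·7H2O, MeOH) should give (Z)-2-{2-[(R)-2,2-dimethyl-1,3-dioxolan-4-yl]ethyl}-3-[dimethyl(phenyl)silyl]prop-2-en-1-ol F13, and NaH/MeI the methyl ether (R)-4-{(Z)-4-[dimethyl(phenyl)silyl]-3-(methoxymethyl)but-3-en-1-yl}-2,2-dimethyl-1,3-dioxolane F14. Iododesilylation with N-iodosuccinimide (2,6-lutidine, (CF3)2CHOH, 0 °C), which proceeds with retention, should give 19.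

Further compounds
F1 | step 23 | (2R,5Z)-2-(tert-butyldimethylsilyloxy)-6-iodo-5-(methoxymethyl)hex-5-en-1-ol | I/C=C(\COC)CC[C@@H](O[Si](C)(C)C(C)(C)C)CO
F2 | step 23 | (2R,5Z)-2-(tert-butyldimethylsilyloxy)-6-iodo-5-(methoxymethyl)hex-5-enal | I/C=C(\COC)CC[C@@H](O[Si](C)(C)C(C)(C)C)C=O
F3 | step 23 | (R,E)-8-ethyl-1-iodo-10-(4,4,5,5-tetramethyl-1,3,2-dioxaborolan-2-yl)dec-9-en-4-one | ICCCC(=O)CCC[C@@H](CC)/C=C/B1OC(C)(C)C(C)(C)O1
F4 | step 23 | [(R,E)-8-ethyl-4-oxo-10-(4,4,5,5-tetramethyl-1,3,2-dioxaborolan-2-yl)dec-9-en-1-yl]zinc iodide | I[Zn]CCCC(=O)CCC[C@@H](CC)/C=C/B1OC(C)(C)C(C)(C)O1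
F5 | step 23 | (S)-1-{[(S)-3-chloro-2-(triethylsilyloxy)propyl]amino}-1-oxopentan-2-yl (2S,4S,13R,14E)-13-ethyl-2,4-dimethyl-5,9-dioxo-15-(4,4,5,5-tetramethyl-1,3,2-dioxaborolan-2-yl)pentadec-14-enoate | ClC[C@@H](O[Si](CC)(CC)CC)CNC(=O)[C@H](CCC)OC(=O)[C@@H](C)C[C@H](C)C(=O)CCCC(=O)CCC[C@@H](CC)/C=C/B1OC(C)(C)C(C)(C)O1
F6 | step 23 | (S)-1-{[(S)-3-chloro-2-hydroxypropyl]amino}-1-oxopentan-2-yl (2S,4S,13R,14E)-13-ethyl-2,4-dimethyl-5,9-dioxo-15-(4,4,5,5-tetramethyl-1,3,2-dioxaborolan-2-yl)pentadec-14-enoate | ClC[C@@H](O)CNC(=O)[C@H](CCC)OC(=O)[C@@H](C)C[C@H](C)C(=O)CCCC(=O)CCC[C@@H](CC)/C=C/B1OC(C)(C)C(C)(C)O1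
F7 | step 23 | (S)-1-[(3-chloro-2-oxopropyl)amino]-1-oxopentan-2-yl (2S,4S,13R,14E)-13-ethyl-2,4-dimethyl-5,9-dioxo-15-(4,4,5,5-tetramethyl-1,3,2-dioxaborolan-2-yl)pentadec-14-enoate | ClCC(=O)CNC(=O)[C@H](CCC)OC(=O)[C@@H](C)C[C@H](C)C(=O)CCCC(=O)CCC[C@@H](CC)/C=C/B1OC(C)(C)C(C)(C)O1
F8 | step 23 | (S)-1-{[(4S,5R,8Z)-5-(tert-butyldimethylsilyloxy)-4-hydroxy-9-iodo-8-(methoxymethyl)-2-oxonon-8-en-1-yl]amino}-1-oxopentan-2-yl (2S,4S,13R,14E)-13-ethyl-2,4-dimethyl-5,9-dioxo-15-(4,4,5,5-tetramethyl-1,3,2-dioxaborolan-2-yl)pentadec-14-enoate | I/C=C(\COC)CC[C@@H](O[Si](C)(C)C(C)(C)C)[C@@H](O)CC(=O)CNC(=O)[C@H](CCC)OC(=O)[C@@H](C)C[C@H](C)C(=O)CCCC(=O)CCC[C@@H](CC)/C=C/B1OC(C)(C)C(C)(C)O1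
F9 | step 20 | (2S,4S)-5-{[(S)-1-{[(S)-3-chloro-2-(triethylsilyloxy)propyl]amino}-1-oxopentan-2-yl]oxy}-2,4-dimethyl-5-oxopentanoic acid | ClC[C@@H](O[Si](CC)(CC)CC)CNC(=O)[C@H](CCC)OC(=O)[C@@H](C)C[C@H](C)C(=O)O
F10 | step 20 | (S)-1-{[(S)-3-chloro-2-(triethylsilyloxy)propyl]amino}-1-oxopentan-2-yl (2S,4S)-2,4-dimethyl-5-oxo-5-(pyridin-2-ylsulfanyl)pentanoate | ClC[C@@H](O[Si](CC)(CC)CC)CNC(=O)[C@H](CCC)OC(=O)[C@@H](C)C[C@H](C)C(=O)Sc1ccccn1
F11 | step 9 | (R)-4-(but-3-yn-1-yl)-2,2-dimethyl-1,3-dioxolane | C#CCC[C@@H]1COC(C)(C)O1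
F12 | step 9 | (Z)-2-{2-[(R)-2,2-dimethyl-1,3-dioxolan-4-yl]ethyl}-3-[dimethyl(phenyl)silyl]prop-2-enal | O=C/C(CC[C@@H]1COC(C)(C)O1)=C\[Si](C)(C)c1ccccc1
F13 | step 9 | (Z)-2-{2-[(R)-2,2-dimethyl-1,3-dioxolan-4-yl]ethyl}-3-[dimethyl(phenyl)silyl]prop-2-en-1-ol | OC/C(CC[C@@H]1COC(C)(C)O1)=C\[Si](C)(C)c1ccccc1
F14 | step 9 | (R)-4-{(Z)-4-[dimethyl(phenyl)silyl]-3-(methoxymethyl)but-3-en-1-yl}-2,2-dimethyl-1,3-dioxolane | COC/C(CC[C@@H]1COC(C)(C)O1)=C\[Si](C)(C)c1ccccc1
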